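Target is what I want from the next flask, and the choice is how much free catalyst to charge for a reading at 5.0 h.

| flask | starting material | second substrate | protic impurity | free catalyst | remark | time |
|---|---|---|---|---|---|---|
| gamma | 0.050 M | 0.050 M | 0.010 M | 0.34 mM | run made earlier |  |
| alpha | 0.050 M | 0.050 M | 0.010 M | 3.5 mM | run made earlier |  |
| ash | 0.050 M | 0.0500 M | 0.0100 M | 1.0 mM |  | 5.0 h |
| larch | 0.050 M | 0.0500 M | 0.0100 M | 0.60 mM |  | 5.0 h |
| cedar | 0.050 M | 0.0500 M | 0.0100 M | 0.25 mM |  | 5.0 h |
| alder | 0.050 M | 0.0500 M | 0.0100 M | 0.30 mM |  | 5.0 h |
| birch | 0.050 M | 0.0500 M | 0.0100 M | 3.0 mM |  | 5.0 h |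
| oak | 0.050 M | 0.0500 M | 0.0100 M | 0.50 mM |  | 5.0 h |

| run | time / h | target / % | starting material / % |
|---|---|---|---|
| gamma | 0.200 | 2.7 | 95.4 |
| gamma | 0.333 | 4.6 | 93.0 |
| gamma | 0.500 | 5.7 | 90.0 |
| gamma | 0.667 | 7.5 | 87.2 |
| gamma | 1.00 | 11.1 | 81.2 |
| gamma | 1.50 | 15.7 | 74.8 |
| gamma | 2.50 | 24.7 | 63.0 |
| alpha | 0.200 | 22.6 | 73.8 |
| alpha | 0.333 | 35.2 | 60.7 |
| alpha | 0.500 | 48.3 | 46.0 |
| alpha | 0.667 | 59.7 | 35.0 |
| alpha | 1.00 | 75.5 | 19.2 |
| alpha | 1.50 | 88.1 | 6.8 |
| alpha | 2.50 | 94.0 | 1.1 |

(readings scatter by 0.3 percentage points)
- the flasks put in order of amount of target, in percent of the starting material charged, best first, at 5.0 h (ash / larch / cedar / alder / birch / oak)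
- the amount of target, in percent of the starting material charged of the flask you put first, at 5.0 h
- the amount of target, in percent of the starting material charged of the flask you put last, at 5.0 h
- the numbers in the tables scatter with a standard deviation of 0.3 percentage points

In the gamma run at 2.50 h, target and starting material leave 12.3% of the charge unaccounted for. If each protic impurity takes one starting material, the impurity is the limiting reagent of this side loss, and the loss stops at a cap of 20.0% of the charge. I call the area under a flask's starting-material curve its exposure X, in hours at full charge, and gamma's is about 2.04 h. Impurity left then falls as exp(−qX), and gamma gives the quench constant q, the impurity's decay per hour of exposure, 0.468 /h. So the loss is L = cap(1 − exp(−qX)).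

Alpha tests this: its readings give X = 0.615 h, so L = 5.00%, and its gap reads 4.90%.

For birch I stretch alpha's curve by the catalyst ratio, which gives X = 0.717 h and L = 5.71%. Alpha still holds 1.1% of its starting material at 2.50 h, and the stretch puts that moment at 2.92 h, earlier than 5.0 h, so I count birch's starting material as converted, and that leaves 94.3% target.

For cedar I do not assume the starting material converted, so I go round. Gamma's target per exposure, scaled to cedar's charge, gives k = 0.0891 /h. Ignoring the loss, starting material left is 64.0%, so X = 4.10 h, target 36.6% and loss 17.1%. Putting that back leaves 46.4% and target 32.6%. Once more, with loss 16.4%, leaves 51.0%, so X = 3.77 h and target 33.6%. Cedar's exposure is longer than birch's and its target lower, so I rank the flasks by falling free catalyst and charge birch's 3.0 mM.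

The forecast reads birch > ash > larch > oak > alder > cedar, with 94.5% for birch and 36% for cedar, above my cedar figure, on the ground that “more catalyst outruns the side reaction”.

The flask gives birch > ash > larch > oak > alder > cedar, with 94.1% in birch and 31.8% in cedar.

    catalyst intermediate A → free catalyst + target (k = 44.0 /h)
    starting material + protic impurity → quenched substrate (k = 10.0 /M/h)
    second substrate + free catalyst ⇌ catalyst intermediate B (K = 160 /M, k = 460 /M/h)
    catalyst intermediate B → free catalyst + second product (k = 100 /h)
    catalyst intermediate B → spent catalyst (k = 0.410 /h)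
    starting material + free catalyst ⇌ catalyst intermediate A (K = 17.0 /M, k = 13000 /M/h)

Quenched substrate stands at 5.85% in birch and 16.6% in cedar. Cedar keeps 17% of its protic impurity, which q turns into an exposure of 3.79 h. For birch's neighbour with 1.20 mM free catalyst, alpha's curve stretched to its last reading at 7.29 h, later than 5.0 h, and q give 43.2% impurity left, and that flask holds 44.2% of its protic impurity at 5.00 h.

The readings come from a simulation with made-up constants; scatter was added.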